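The route rests on cutting pyran ring B at the O–C10 bond. C10, the fully substituted ring-B/ring-C carbon that bears the pyran oxygen, a methyl group and the C9 and C1 chains, is formed when the single free phenol (Cf–OH) of an open-chain (E)-allylic methyl carbonate attacks a palladium-bound C8–C9–C10 allyl unit at C10; one operation closes ring B, sets C10 under ligand control and leaves a C9=C8 vinyl handle. The precursor carries the auxiliary-set C1 centre with a benzyl-protected C2 arm, and its Cb and Cd oxygens as MOM ethers, so that ring C (C8 alkylation, C2–C3 coupling, metathesis) and the ring-A end game stay mild.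

Key step: step 15

Labels: ring A is Ca (acyl carbon), Cb, Cc, Cd, Ce, Cf (pyran oxygen); C7′ is the pyran CH2; ring C is C1–C10; C11 is the carbinol carbon. MOM = methoxymethyl, TIPS = triisopropylsilyl, Bn = benzyl. Ar = 2,4-bis(methoxymethoxy)-3-methyl-6-[(triisopropylsilyl)oxy]phenyl. Chr = (2R,3R)-3-[(benzyloxy)methyl]-5,7-bis(methoxymethoxy)-2,6-dimethylchroman-2-yl.

Remark on the precursor design: Cb–O and Cd–O are MOM ethers (ortho-directing for the late Ca lithiation, removable with mild acid beside the C11 carbinol and the ring-C alkene), C2–O is a benzyl ether (inert to the fluoride that frees Cf–OH), and the E alkene is carried geometrically pure.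

Assumption: the ligand antipode that places C9 trans to C2 is taken to be the (1S,2S) form, by analogy with (E)-configured 2-hydroxyaryl allyl carbonates that lack the C1 centre; a first pair of runs with both antipodes is to confirm it.

Step 1
Reactants: 1 2-methylbenzene-1,3-diol
Product: 2 1,3-bis(methoxymethoxy)-2-methylbenzene
Conditions: MeOCH2Cl (2.6 equiv), iPr2NEt, CH2Cl2, 0 °C to rt
Reagents that add atoms: chloromethyl methyl ether, COCCl
Why: Both phenols are alkylated by the α-chloro ether under amine base (Williamson-type acetal formation); no stereocenter is involved.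

Step 2
Reactants: 2 1,3-bis(methoxymethoxy)-2-methylbenzene
Product: 4 3,5-bis(methoxymethoxy)-4-methylphenol, via aryl pinacol boronate 3 (not isolated)
Conditions: [Ir(OMe)(cod)]2 (1.5 mol%), 4,4′-di-tert-butyl-2,2′-bipyridine (3 mol%), B2pin2 (0.6 equiv), THF, 80 °C; then 30% H2O2, aq NaOH, 0 °C
Reagents that add atoms: hydrogen peroxide, OO; bis(pinacolato)diboron, CC1(C)OB(OC1(C)C)B1OC(C)(C)C(C)(C)O1 (boron held in 3 only)
Why: Sterically controlled iridium-catalysed C–H borylation should take the only ring position without an ortho substituent (para to the methyl group), and oxidation of the C–B bond in the same pot (borylation–oxidation sequence) marks the future Cf oxygen as the single free phenol.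

Step 3
Reactants: 4 3,5-bis(methoxymethoxy)-4-methylphenol
Product: 5 6-hydroxy-2,4-bis(methoxymethoxy)-3-methylbenzaldehyde
Conditions: MgCl2 (2 equiv), Et3N (4 equiv), paraformaldehyde (6 equiv), MeCN, reflux
Reagents that add atoms: formaldehyde (as paraformaldehyde), C=O
Why: Magnesium-phenoxide-directed ortho-formylation (Casnati–Skattebøl reaction) should give one aldehyde because the two positions ortho to the hydroxyl are equivalent, excess formaldehyde acting as hydride acceptor; the new carbon is C7′.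

Step 4
Reactants: 5 6-hydroxy-2,4-bis(methoxymethoxy)-3-methylbenzaldehyde
Product: 6 2,4-bis(methoxymethoxy)-3-methyl-6-[(triisopropylsilyl)oxy]benzaldehyde (Ar–CHO)
Conditions: iPr3SiCl, imidazole, DMAP (cat.), DMF, 40 °C
Reagents that add atoms: chlorotriisopropylsilane, CC(C)[Si](Cl)(C(C)C)C(C)C
Why: Silylation of the hydrogen-bonded phenol, the bulky triisopropylsilyl ether being chosen because it has to outlast hydroperoxide, methyllithium and sodium hydride in steps 9 to 11.

Step 5
Reactants: 7 (S)-4-benzyl-1,3-oxazolidin-2-one; 8 2-(diethoxyphosphoryl)acetic acid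
Product: 10 (S)-4-benzyl-3-[2-(diethoxyphosphoryl)acetyl]-1,3-oxazolidin-2-one, via mixed pivalic anhydride 9 (not isolated)
Conditions: t-BuCOCl, Et3N, THF, −20 °C; then 7, LiCl, rt
Reagents that add atoms: pivaloyl chloride, CC(C)(C)C(=O)Cl (held in 9 only)
Why: N-Acylation of the oxazolidinone by the mixed anhydride under LiCl/Et3N activation should give the phosphonate reagent; no stereocenter is formed.

Step 6
Reactants: 6 Ar–CHO; 10 (S)-4-benzyl-3-[2-(diethoxyphosphoryl)acetyl]-1,3-oxazolidin-2-one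
Product: 11 (S)-4-benzyl-3-[(E)-3-Ar-prop-2-enoyl]-1,3-oxazolidin-2-one
Conditions: LiCl, iPr2NEt, MeCN, rt
Reagents that add atoms: none
Why: Horner–Wadsworth–Emmons olefination under Masamune–Roush conditions is mild enough for the aryl silyl ether and should give the E enoyl imide.

Step 7
Reactants: 11 (S)-4-benzyl-3-[(E)-3-Ar-prop-2-enoyl]-1,3-oxazolidin-2-one
Product: 12 (S)-4-benzyl-3-(3-Ar-propanoyl)-1,3-oxazolidin-2-one
Conditions: H2 (1 atm), 10% Pd/C, EtOAc, rt
Reagents that add atoms: none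
Why: Catalytic hydrogenation saturates the conjugated C=C bond while the silyl ether, the acetals and the imide are inert.

Step 8
Reactants: 12 (S)-4-benzyl-3-(3-Ar-propanoyl)-1,3-oxazolidin-2-one
Product: 14 (S)-4-benzyl-3-[(2R)-3-Ar-2-[(benzyloxy)methyl]propanoyl]-1,3-oxazolidin-2-one, via sodium enolate 13 (not isolated)
Conditions: NaN(SiMe3)2, THF, −78 °C; BnOCH2Cl (3 equiv), −78 to −20 °C
Reagents that add atoms: benzyl chloromethyl ether, ClCOCc1ccccc1; sodium bis(trimethylsilyl)amide, [Na+].C[Si](C)(C)[N-][Si](C)(C)C (sodium held in 13 only)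
Why: Oxazolidinone-enolate alkylation (Evans alkylation): the chelated Z sodium enolate is alkylated by the α-chloro ether on the face opposite the C4 benzyl group, which should set C1 as drawn and bring in C2 as its benzyl ether without a Lewis acid that would endanger the MOM ethers.

Step 9
Reactants: 14 (S)-4-benzyl-3-[(2R)-3-Ar-2-[(benzyloxy)methyl]propanoyl]-1,3-oxazolidin-2-one
Product: 16 (2R)-3-Ar-2-[(benzyloxy)methyl]propanoic acid, via peroxy acid 15 (not isolated)
Conditions: LiOH, 30% H2O2, THF/H2O, 0 °C; then aq Na2SO3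
Reagents that add atoms: hydrogen peroxide, OO
Why: Hydroperoxide anion attacks the exocyclic imide carbonyl selectively (LiOOH cleavage) and sulfite reduces the peracid, so C1 is not enolised and the auxiliary 7 is recovered.

Step 10
Reactants: 16 (2R)-3-Ar-2-[(benzyloxy)methyl]propanoic acid
Product: 17 (3R)-4-Ar-3-[(benzyloxy)methyl]butan-2-one
Conditions: MeLi (2.5 equiv), Et2O, 0 °C; inverse quench into cold aq NH4Cl
Reagents that add atoms: methyllithium, [Li]C
Why: Addition of methyllithium to the lithium carboxylate stops at the geminal dialkoxide, which gives the methyl ketone only on aqueous work-up (ketone synthesis from carboxylic acids), leaving C1 untouched.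

Step 11
Reactants: 17 (3R)-4-Ar-3-[(benzyloxy)methyl]butan-2-one
Product: 18 ethyl (2E,4S)-5-Ar-4-[(benzyloxy)methyl]-3-methylpent-2-enoate
Conditions: (EtO)2P(O)CH2CO2Et (3 equiv), NaH, THF, 0 to 45 °C; E isomer separated by chromatography
Reagents that add atoms: triethyl phosphonoacetate, CCOC(=O)CP(=O)(OCC)OCC
Why: Horner–Wadsworth–Emmons olefination of the methyl ketone should favour the E enoate (ester trans to the branched C1 substituent), and any Z isomer is removed because step 15 needs a geometrically pure substrate.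

Step 12
Reactants: 18 ethyl (2E,4S)-5-Ar-4-[(benzyloxy)methyl]-3-methylpent-2-enoate
Product: 19 (2E,4S)-5-Ar-4-[(benzyloxy)methyl]-3-methylpent-2-en-1-ol
Conditions: iBu2AlH (2.5 equiv), CH2Cl2, −78 °C; aq potassium sodium tartrate
Reagents that add atoms: none
Why: 1,2-Reduction of the conjugated ester by the aluminium hydride at low temperature gives the allylic alcohol without touching the trisubstituted alkene.

Step 13
Reactants: 19 (2E,4S)-5-Ar-4-[(benzyloxy)methyl]-3-methylpent-2-en-1-ol
Product: 20 (2E,4S)-5-Ar-4-[(benzyloxy)methyl]-3-methylpent-2-en-1-yl methyl carbonate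
Conditions: MeOCOCl, pyridine, CH2Cl2, 0 °C
Reagents that add atoms: methyl chloroformate, COC(=O)Cl
Why: Acylation of the primary allylic alcohol with the chloroformate installs the leaving group for ionisation.

Step 14
Reactants: 20 (2E,4S)-5-Ar-4-[(benzyloxy)methyl]-3-methylpent-2-en-1-yl methyl carbonate
Product: 21 (2E,4S)-4-[(benzyloxy)methyl]-5-[6-hydroxy-2,4-bis(methoxymethoxy)-3-methylphenyl]-3-methylpent-2-en-1-yl methyl carbonate
Conditions: Bu4NF (1.1 equiv), AcOH (1.2 equiv), THF, 0 °C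
Reagents that add atoms: none
Why: Fluoride cleaves the aryl O–Si bond (desilylation) and acetic acid keeps the liberated phenol protonated so that the allylic carbonate is not attacked, the benzyl and MOM ethers being inert.

Step 15
Reactants: 21 (2E,4S)-4-[(benzyloxy)methyl]-5-[6-hydroxy-2,4-bis(methoxymethoxy)-3-methylphenyl]-3-methylpent-2-en-1-yl methyl carbonate
Product: 22 (2R,3R)-3-[(benzyloxy)methyl]-2-ethenyl-5,7-bis(methoxymethoxy)-2,6-dimethylchromane
Conditions: Pd2(dba)3·CHCl3 (2.5 mol%), (1S,2S)-N,N′-bis[2-(diphenylphosphino)benzoyl]cyclohexane-1,2-diamine (7.5 mol%), AcOH (1 equiv), CH2Cl2, rt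
Reagents that add atoms: none
Why: Zerovalent palladium ionises the primary allylic carbonate (loss of CO2 and methoxide) to a cationic C8–C9–C10 allyl complex of divalent palladium, and the Cf phenol attacks the allyl carbon C10 on the face away from the metal; this is an intramolecular Tsuji–Trost O-allylation, the asymmetric allylic alkylation of phenols known for 2-methyl-2-vinylchromans. Ring B closes in the 6-exo mode at the substituted allyl terminus, since attack at C8 would require an eight-membered ring. The new stereocenter C10 is controlled by the chiral pocket of the diphosphine, which selects the face of the allyl unit, while C1 is carried through unchanged. The step needs diastereoselectivity for C9 trans to C2 and regioselectivity among the ring-A oxygens: the first rests on the geometrically pure E carbonate, on acetic acid that lets the diastereomeric allyl complexes interconvert before ring closure and on the choice of ligand antipode, and the second is secured because Cd–O and Cb–O are capped as MOM ethers and only Cf–OH is free.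

Step 16
Reactants: 22 (2R,3R)-3-[(benzyloxy)methyl]-2-ethenyl-5,7-bis(methoxymethoxy)-2,6-dimethylchromane
Product: 24 2-Chr-ethan-1-ol, via B-alkyl-9-BBN adduct 23 (not isolated)
Conditions: 9-BBN (2 equiv), THF, rt to 50 °C; then aq NaOH, 30% H2O2, 0 °C to rt
Reagents that add atoms: hydrogen peroxide, OO; 9-borabicyclo[3.3.1]nonane, [H]B1C2CCCC1CCC2 (boron held in 23 only)
Why: Hydroboration of the vinyl group with the bulky borane places boron on the terminal carbon C8 (anti-Markovnikov) and alkaline peroxide oxidation gives the primary alcohol, C10 not being affected.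

Step 17
Reactants: 24 2-Chr-ethan-1-ol
Product: 25 2-Chr-ethyl trifluoromethanesulfonate
Conditions: Tf2O (1.2 equiv), 2,6-lutidine, CH2Cl2, −78 °C; cold aqueous wash, used at once
Reagents that add atoms: trifluoromethanesulfonic anhydride, O=S(=O)(OS(=O)(=O)C(F)(F)F)C(F)(F)F
Why: O-Sulfonylation of the primary alcohol at low temperature gives an alkyl triflate, an electrophile reactive enough for an imide enolate at −78 °C.

Step 18
Reactants: 26 (R)-4-benzyl-1,3-oxazolidin-2-one
Product: 27 (R)-4-benzyl-3-[(E)-but-2-enoyl]-1,3-oxazolidin-2-one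
Conditions: (E)-but-2-enoic anhydride, Et3N, LiCl, THF, rt
Reagents that add atoms: crotonic anhydride, C/C=C/C(=O)OC(=O)/C=C/C
Why: N-Acylation of the oxazolidinone with the anhydride under LiCl/Et3N activation; no stereocenter is formed.

Step 19
Reactants: 27 (R)-4-benzyl-3-[(E)-but-2-enoyl]-1,3-oxazolidin-2-one; 25 2-Chr-ethyl trifluoromethanesulfonate
Product: 29 (R)-4-benzyl-3-[(2R)-2-(2-Chr-ethyl)but-3-enoyl]-1,3-oxazolidin-2-one, via sodium dienolate 28 (not isolated)
Conditions: 27 (2 equiv), NaN(SiMe3)2 (1.9 equiv), THF, −78 °C; then 25, −78 to −45 °C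
Reagents that add atoms: sodium bis(trimethylsilyl)amide, [Na+].C[Si](C)(C)[N-][Si](C)(C)C (sodium held in 28 only)
Why: γ-Deprotonation of the crotonyl imide gives the chelated dienolate, which is alkylated at its α-carbon by the triflate on the face opposite the C4 benzyl group (deconjugative oxazolidinone alkylation), so that C7 should be set as drawn and the C6=C5 vinyl group is formed in the same step.

Step 20
Reactants: 29 (R)-4-benzyl-3-[(2R)-2-(2-Chr-ethyl)but-3-enoyl]-1,3-oxazolidin-2-one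
Product: 30 methyl (2R)-2-(2-Chr-ethyl)but-3-enoate
Conditions: MeMgBr (1.2 equiv) added to MeOH/CH2Cl2, 0 °C; then 29, 0 °C
Reagents that add atoms: methanol, CO
Why: Bromomagnesium methoxide attacks the exocyclic carbonyl (transesterification of an N-acyl oxazolidinone), a non-epimerising way to trade the auxiliary for a methyl ester.

Step 21
Reactants: 30 methyl (2R)-2-(2-Chr-ethyl)but-3-enoate
Product: 31 (3R)-3-(2-Chr-ethyl)-2-methylpent-4-en-2-ol
Conditions: MeMgBr (4 equiv), CeCl3 (4 equiv), THF, −78 to 0 °C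
Reagents that add atoms: methylmagnesium bromide, C[Mg]Br
Why: Double addition of the weakly basic methylcerium reagent to the ester (organocerium addition) should build the C11 dimethylcarbinol without enolising the allylic C7–H, so that C7 keeps its configuration.

Step 22
Reactants: 31 (3R)-3-(2-Chr-ethyl)-2-methylpent-4-en-2-ol
Product: 32 (3R)-3-{2-[(2R,3R)-3-(hydroxymethyl)-5,7-bis(methoxymethoxy)-2,6-dimethylchroman-2-yl]ethyl}-2-methylpent-4-en-2-ol
Conditions: lithium 4,4′-di-tert-butylbiphenylide (5 equiv), THF, −78 °C; aq NH4Cl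
Reagents that add atoms: none
Why: Single-electron transfer from the arene radical anion cleaves the benzylic C–O bond (reductive debenzylation), which leaves the isolated vinyl group, the acetals and the aryl ethers alone, as hydrogenolysis would not.

Step 23
Reactants: 32 (3R)-3-{2-[(2R,3R)-3-(hydroxymethyl)-5,7-bis(methoxymethoxy)-2,6-dimethylchroman-2-yl]ethyl}-2-methylpent-4-en-2-ol
Product: 33 {(2R,3R)-2-[(3R)-3-ethenyl-4-hydroxy-4-methylpentyl]-5,7-bis(methoxymethoxy)-2,6-dimethylchroman-3-yl}methyl 4-methylbenzenesulfonate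
Conditions: TsCl (1.3 equiv), pyridine, DMAP (cat.), CH2Cl2, 0 °C to rt
Reagents that add atoms: 4-methylbenzenesulfonyl chloride, Cc1ccc(cc1)S(Cl)(=O)=O
Why: Sulfonylation takes the primary C2 hydroxyl selectively because the tertiary C11 hydroxyl is too hindered to react.

Step 24
Reactants: 34 methyl (S)-3-hydroxy-2-methylpropanoate
Product: 35 methyl (S)-3-[(tert-butyldimethylsilyl)oxy]-2-methylpropanoate
Conditions: t-BuMe2SiCl, imidazole, CH2Cl2, rt
Reagents that add atoms: tert-butylchlorodimethylsilane, CC(C)(C)[Si](C)(C)Cl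
Why: Silylation of the primary alcohol of the chiral-pool ester that supplies C3, C4 (with its methyl group) and C5.

Step 25
Reactants: 35 methyl (S)-3-[(tert-butyldimethylsilyl)oxy]-2-methylpropanoate
Product: 36 (S)-3-[(tert-butyldimethylsilyl)oxy]-2-methylpropanal
Conditions: iBu2AlH (1.05 equiv), CH2Cl2, −78 °C; MeOH, then aq potassium sodium tartrate
Reagents that add atoms: none
Why: Partial reduction of the ester at −78 °C stops at the aldehyde because the tetrahedral aluminium alkoxide survives until the quench, and the α-stereocenter (future C4) is kept.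

Step 26
Reactants: 36 (S)-3-[(tert-butyldimethylsilyl)oxy]-2-methylpropanal
Product: 37 (R)-tert-butyldimethyl[(2-methylbut-3-en-1-yl)oxy]silane
Conditions: Ph3PCH3Br, KOtBu, THF, 0 °C
Reagents that add atoms: methyltriphenylphosphonium bromide, C[P+](c1ccccc1)(c1ccccc1)c1ccccc1.[Br-]
Why: Wittig methylenation with the non-stabilised ylide converts the aldehyde into the terminal alkene at low temperature, which limits epimerisation next to the carbonyl.

Step 27
Reactants: 37 (R)-tert-butyldimethyl[(2-methylbut-3-en-1-yl)oxy]silane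
Product: 38 (R)-4-bromo-3-methylbut-1-ene
Conditions: Ph3PBr2, CH2Cl2, 0 °C to rt
Reagents that add atoms: dibromotriphenylphosphorane, BrP(Br)(c1ccccc1)(c1ccccc1)c1ccccc1
Why: The phosphorus dibromide converts the primary silyl ether directly into the bromide through an oxyphosphonium ion and SN2 displacement at CH2 (Appel-type bromination), so the adjacent stereocenter is untouched.

Step 28
Reactants: 38 (R)-4-bromo-3-methylbut-1-ene; 33 {(2R,3R)-2-[(3R)-3-ethenyl-4-hydroxy-4-methylpentyl]-5,7-bis(methoxymethoxy)-2,6-dimethylchroman-3-yl}methyl 4-methylbenzenesulfonate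
Product: 40 (3R)-3-{2-[(2R,3S)-5,7-bis(methoxymethoxy)-2,6-dimethyl-3-[(3S)-3-methylpent-4-en-1-yl]chroman-2-yl]ethyl}-2-methylpent-4-en-2-ol, via Grignard reagent 39 (not isolated)
Conditions: 38 (3 equiv), Mg, THF, 0 °C to rt, used at once; then 33, Li2CuCl4 (5 mol%), THF, −30 °C to rt
Reagents that add atoms: magnesium, [Mg] (held in 39 only)
Why: Copper-catalysed sp3–sp3 cross-coupling of a primary tosylate with a Grignard reagent (Kochi–Schlosser coupling) forms the C2–C3 bond, the stereocenters C1 and C4 not being at the reacting carbons and one equivalent of 39 being consumed by the C11 hydroxyl.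

Step 29
Reactants: 40 (3R)-3-{2-[(2R,3S)-5,7-bis(methoxymethoxy)-2,6-dimethyl-3-[(3S)-3-methylpent-4-en-1-yl]chroman-2-yl]ethyl}-2-methylpent-4-en-2-ol
Product: 41 ring-closed (5Z)-tricycle (C1 S; C4 S; C7 R; C10 R) with free C11 carbinol, aromatic ring A, Cb/Cd MOM ethers and Ca–H
Conditions: RuCl2(=CHPh)(H2IMes)(PCy3) (second-generation Grubbs catalyst, 10 mol%), degassed CH2Cl2 (1 mM), 40 °C
Reagents that add atoms: none
Why: Ring-closing metathesis of the two terminal vinyl groups closes ring C at C5=C6 with loss of ethene; the two arms leave the adjacent ring atoms C10 and C1 of a rigid chroman, and the Z alkene is expected because cis-cyclodecene is the less strained isomer and the carbene catalyst equilibrates the products.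

Step 30
Reactants: 41 ring-closed (5Z)-tricycle
Product: 43 Ca-isobutyryl derivative of 41 (aryl isopropyl ketone; MOM ethers and C11 carbinol kept), via aryllithium alkoxide 42 (not isolated)
Conditions: n-BuLi (2.5 equiv), TMEDA, THF, −78 to −20 °C; then i-PrCON(OMe)Me (3 equiv), −78 to 0 °C
Reagents that add atoms: N-methoxy-N-methylisobutyramide, CC(C)C(=O)N(C)OC; n-butyllithium, [Li]CCCC (lithium held in 42 only)
Why: Directed ortho-metalation: after the alkoxide has formed, butyllithium removes Ca–H, the only ring hydrogen, flanked by the pyran oxygen and a MOM ether, and the aryllithium is acylated by the Weinreb amide, whose chelated adduct prevents over-addition.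

Step 31
Reactants: 43 Ca-isobutyryl derivative of 41
Product: 44 Ca-isobutyryl Cb,Cd-diphenol (both MOM groups removed)
Conditions: p-TsOH·H2O (0.3 equiv), MeOH, rt
Reagents that add atoms: none
Why: Acid-catalysed transacetalisation to methanol frees both phenols, since aryl MOM ethers ortho and para to an acyl group leave under conditions mild enough for the tertiary carbinol and the ring-C alkene.

Step 32
Reactants: 44 Ca-isobutyryl Cb,Cd-diphenol
Product: 45 CNP0564661.1 (target)
Conditions: NaOMe (3 equiv), MeI (1.3 equiv), MeOH, 0 °C to rt; dilute aq citric acid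
Reagents that add atoms: iodomethane, CI
Why: Dearomative C-methylation of an acylphloroglucinol: in the dianion the carbon Cc, flanked by two oxyanions and bearing only a methyl group, is the most nucleophilic ring carbon, and its alkylation gives the gem-dimethyl cyclohexadienone, which on acidification takes the hydrogen-bonded enol form of the target.

Compound list

1 | 2-methylbenzene-1,3-diol | Cc1c(O)cccc1O | starting material
2 | 1,3-bis(methoxymethoxy)-2-methylbenzene | Cc1c(OCOC)cccc1OCOC | intermediate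
3 | 2-[3,5-bis(methoxymethoxy)-4-methylphenyl]-4,4,5,5-tetramethyl-1,3,2-dioxaborolane | Cc1c(OCOC)cc(cc1OCOC)B1OC(C)(C)C(C)(C)O1 | intermediate (not isolated)
4 | 3,5-bis(methoxymethoxy)-4-methylphenol | Cc1c(OCOC)cc(O)cc1OCOC | intermediate
5 | 6-hydroxy-2,4-bis(methoxymethoxy)-3-methylbenzaldehyde | O=Cc1c(O)cc(OCOC)c(C)c1OCOC | intermediate
6 | 2,4-bis(methoxymethoxy)-3-methyl-6-[(triisopropylsilyl)oxy]benzaldehyde | O=Cc1c(O[Si](C(C)C)(C(C)C)C(C)C)cc(OCOC)c(C)c1OCOC | intermediate
7 | (S)-4-benzyl-1,3-oxazolidin-2-one | O=C1N[C@@H](Cc2ccccc2)CO1 | starting material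
8 | 2-(diethoxyphosphoryl)acetic acid | CCOP(=O)(CC(=O)O)OCC | starting material
9 | 2-(diethoxyphosphoryl)acetic pivalic anhydride | CCOP(=O)(CC(=O)OC(=O)C(C)(C)C)OCC | intermediate (not isolated)
10 | (S)-4-benzyl-3-[2-(diethoxyphosphoryl)acetyl]-1,3-oxazolidin-2-one | CCOP(=O)(CC(=O)N1[C@@H](Cc2ccccc2)COC1=O)OCC | intermediate
11 | (S)-4-benzyl-3-[(E)-3-{2,4-bis(methoxymethoxy)-3-methyl-6-[(triisopropylsilyl)oxy]phenyl}prop-2-enoyl]-1,3-oxazolidin-2-one | O=C(/C=C/c1c(O[Si](C(C)C)(C(C)C)C(C)C)cc(OCOC)c(C)c1OCOC)N1[C@@H](Cc2ccccc2)COC1=O | intermediate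
12 | (S)-4-benzyl-3-(3-{2,4-bis(methoxymethoxy)-3-methyl-6-[(triisopropylsilyl)oxy]phenyl}propanoyl)-1,3-oxazolidin-2-one | O=C(CCc1c(O[Si](C(C)C)(C(C)C)C(C)C)cc(OCOC)c(C)c1OCOC)N1[C@@H](Cc2ccccc2)COC1=O | intermediate
13 | sodium (Z)-enolate of 12 | [Na+].[O-]/C(=C\Cc1c(O[Si](C(C)C)(C(C)C)C(C)C)cc(OCOC)c(C)c1OCOC)N1[C@@H](Cc2ccccc2)COC1=O | intermediate (not isolated)
14 | (S)-4-benzyl-3-[(2R)-2-[(benzyloxy)methyl]-3-{2,4-bis(methoxymethoxy)-3-methyl-6-[(triisopropylsilyl)oxy]phenyl}propanoyl]-1,3-oxazolidin-2-one | O=C([C@@H](COCc1ccccc1)Cc1c(O[Si](C(C)C)(C(C)C)C(C)C)cc(OCOC)c(C)c1OCOC)N1[C@@H](Cc2ccccc2)COC1=O | intermediate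
15 | (2R)-2-[(benzyloxy)methyl]-3-{2,4-bis(methoxymethoxy)-3-methyl-6-[(triisopropylsilyl)oxy]phenyl}propaneperoxoic acid | OOC(=O)[C@@H](COCc1ccccc1)Cc1c(O[Si](C(C)C)(C(C)C)C(C)C)cc(OCOC)c(C)c1OCOC | intermediate (not isolated)
16 | (2R)-2-[(benzyloxy)methyl]-3-{2,4-bis(methoxymethoxy)-3-methyl-6-[(triisopropylsilyl)oxy]phenyl}propanoic acid | OC(=O)[C@@H](COCc1ccccc1)Cc1c(O[Si](C(C)C)(C(C)C)C(C)C)cc(OCOC)c(C)c1OCOC | intermediate
17 | (3R)-3-[(benzyloxy)methyl]-4-{2,4-bis(methoxymethoxy)-3-methyl-6-[(triisopropylsilyl)oxy]phenyl}butan-2-one | CC(=O)[C@@H](COCc1ccccc1)Cc1c(O[Si](C(C)C)(C(C)C)C(C)C)cc(OCOC)c(C)c1OCOC | intermediate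
18 | ethyl (2E,4S)-4-[(benzyloxy)methyl]-5-{2,4-bis(methoxymethoxy)-3-methyl-6-[(triisopropylsilyl)oxy]phenyl}-3-methylpent-2-enoate | CCOC(=O)/C=C(\C)[C@@H](COCc1ccccc1)Cc1c(O[Si](C(C)C)(C(C)C)C(C)C)cc(OCOC)c(C)c1OCOC | intermediate
19 | (2E,4S)-4-[(benzyloxy)methyl]-5-{2,4-bis(methoxymethoxy)-3-methyl-6-[(triisopropylsilyl)oxy]phenyl}-3-methylpent-2-en-1-ol | OC/C=C(\C)[C@@H](COCc1ccccc1)Cc1c(O[Si](C(C)C)(C(C)C)C(C)C)cc(OCOC)c(C)c1OCOC | intermediate
20 | (2E,4S)-4-[(benzyloxy)methyl]-5-{2,4-bis(methoxymethoxy)-3-methyl-6-[(triisopropylsilyl)oxy]phenyl}-3-methylpent-2-en-1-yl methyl carbonate | COC(=O)OC/C=C(\C)[C@@H](COCc1ccccc1)Cc1c(O[Si](C(C)C)(C(C)C)C(C)C)cc(OCOC)c(C)c1OCOC | intermediate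
21 | (2E,4S)-4-[(benzyloxy)methyl]-5-[6-hydroxy-2,4-bis(methoxymethoxy)-3-methylphenyl]-3-methylpent-2-en-1-yl methyl carbonate (key-step precursor) | COC(=O)OC/C=C(\C)[C@@H](COCc1ccccc1)Cc1c(O)cc(OCOC)c(C)c1OCOC | intermediate
22 | (2R,3R)-3-[(benzyloxy)methyl]-2-ethenyl-5,7-bis(methoxymethoxy)-2,6-dimethylchromane (key-step product) | COCOc1c(C)c(OCOC)c2c(c1)O[C@](C)(C=C)[C@@H](COCc1ccccc1)C2 | intermediate
23 | 9-{2-[(2R,3R)-3-[(benzyloxy)methyl]-5,7-bis(methoxymethoxy)-2,6-dimethylchroman-2-yl]ethyl}-9-borabicyclo[3.3.1]nonane | COCOc1c(C)c(OCOC)c2c(c1)O[C@](C)(CCB1C3CCCC1CCC3)[C@@H](COCc1ccccc1)C2 | intermediate (not isolated)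
24 | 2-[(2R,3R)-3-[(benzyloxy)methyl]-5,7-bis(methoxymethoxy)-2,6-dimethylchroman-2-yl]ethan-1-ol | COCOc1c(C)c(OCOC)c2c(c1)O[C@](C)(CCO)[C@@H](COCc1ccccc1)C2 | intermediate
25 | 2-[(2R,3R)-3-[(benzyloxy)methyl]-5,7-bis(methoxymethoxy)-2,6-dimethylchroman-2-yl]ethyl trifluoromethanesulfonate | COCOc1c(C)c(OCOC)c2c(c1)O[C@](C)(CCOS(=O)(=O)C(F)(F)F)[C@@H](COCc1ccccc1)C2 | intermediate
26 | (R)-4-benzyl-1,3-oxazolidin-2-one | O=C1N[C@H](Cc2ccccc2)CO1 | starting material
27 | (R)-4-benzyl-3-[(E)-but-2-enoyl]-1,3-oxazolidin-2-one | C/C=C/C(=O)N1[C@H](Cc2ccccc2)COC1=O | intermediate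
28 | sodium (Z)-dienolate of 27 | [Na+].[O-]/C(=C\C=C)N1[C@H](Cc2ccccc2)COC1=O | intermediate (not isolated)
29 | (R)-4-benzyl-3-[(2R)-2-{2-[(2R,3R)-3-[(benzyloxy)methyl]-5,7-bis(methoxymethoxy)-2,6-dimethylchroman-2-yl]ethyl}but-3-enoyl]-1,3-oxazolidin-2-one | COCOc1c(C)c(OCOC)c2c(c1)O[C@](C)(CC[C@@H](C(=O)N1[C@H](Cc3ccccc3)COC1=O)C=C)[C@@H](COCc1ccccc1)C2 | intermediate
30 | methyl (2R)-2-{2-[(2R,3R)-3-[(benzyloxy)methyl]-5,7-bis(methoxymethoxy)-2,6-dimethylchroman-2-yl]ethyl}but-3-enoate | COCOc1c(C)c(OCOC)c2c(c1)O[C@](C)(CC[C@@H](C(=O)OC)C=C)[C@@H](COCc1ccccc1)C2 | intermediate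
31 | (3R)-3-{2-[(2R,3R)-3-[(benzyloxy)methyl]-5,7-bis(methoxymethoxy)-2,6-dimethylchroman-2-yl]ethyl}-2-methylpent-4-en-2-ol | COCOc1c(C)c(OCOC)c2c(c1)O[C@](C)(CC[C@@H](C(C)(C)O)C=C)[C@@H](COCc1ccccc1)C2 | intermediate
32 | (3R)-3-{2-[(2R,3R)-3-(hydroxymethyl)-5,7-bis(methoxymethoxy)-2,6-dimethylchroman-2-yl]ethyl}-2-methylpent-4-en-2-ol | COCOc1c(C)c(OCOC)c2c(c1)O[C@](C)(CC[C@@H](C(C)(C)O)C=C)[C@@H](CO)C2 | intermediate
33 | {(2R,3R)-2-[(3R)-3-ethenyl-4-hydroxy-4-methylpentyl]-5,7-bis(methoxymethoxy)-2,6-dimethylchroman-3-yl}methyl 4-methylbenzenesulfonate | COCOc1c(C)c(OCOC)c2c(c1)O[C@](C)(CC[C@@H](C(C)(C)O)C=C)[C@@H](COS(=O)(=O)c1ccc(C)cc1)C2 | intermediate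
34 | methyl (S)-3-hydroxy-2-methylpropanoate | COC(=O)[C@@H](C)CO | starting material
35 | methyl (S)-3-[(tert-butyldimethylsilyl)oxy]-2-methylpropanoate | COC(=O)[C@@H](C)CO[Si](C)(C)C(C)(C)C | intermediate
36 | (S)-3-[(tert-butyldimethylsilyl)oxy]-2-methylpropanal | O=C[C@@H](C)CO[Si](C)(C)C(C)(C)C | intermediate
37 | (R)-tert-butyldimethyl[(2-methylbut-3-en-1-yl)oxy]silane | C=C[C@@H](C)CO[Si](C)(C)C(C)(C)C | intermediate
38 | (R)-4-bromo-3-methylbut-1-ene | C=C[C@@H](C)CBr | intermediate
39 | [(R)-2-methylbut-3-en-1-yl]magnesium bromide | C=C[C@@H](C)C[Mg]Br | intermediate (not isolated)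
40 | (3R)-3-{2-[(2R,3S)-5,7-bis(methoxymethoxy)-2,6-dimethyl-3-[(3S)-3-methylpent-4-en-1-yl]chroman-2-yl]ethyl}-2-methylpent-4-en-2-ol | COCOc1c(C)c(OCOC)c2c(c1)O[C@](C)(CC[C@@H](C(C)(C)O)C=C)[C@@H](CC[C@H](C)C=C)C2 | intermediate
41 | (5Z)-tricycle: chroman trans-fused at C10/C1 to ten-membered ring C (C1 S, C4 S, C7 R, C10 R), C7 bearing the C11 dimethylcarbinol, ring A aromatic with Cb/Cd MOM ethers, Cc methyl and Ca–H | COCOc1c(C)c(OCOC)c2c(c1)O[C@]1(C)CC[C@@H](C(C)(C)O)/C=C\[C@@H](C)CC[C@H]1C2 | intermediate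
42 | Ca-lithio derivative of 41 as its C11 lithium alkoxide | [Li]c1c(OCOC)c(C)c(OCOC)c2c1O[C@]1(C)CC[C@@H](C(C)(C)O[Li])/C=C\[C@@H](C)CC[C@H]1C2 | intermediate (not isolated)
43 | Ca-(2-methylpropanoyl) derivative of 41 | CC(C)C(=O)c1c(OCOC)c(C)c(OCOC)c2c1O[C@]1(C)CC[C@@H](C(C)(C)O)/C=C\[C@@H](C)CC[C@H]1C2 | intermediate
44 | Ca-(2-methylpropanoyl) Cb,Cd-diphenol of the (5Z)-tricycle | CC(C)C(=O)c1c(O)c(C)c(O)c2c1O[C@]1(C)CC[C@@H](C(C)(C)O)/C=C\[C@@H](C)CC[C@H]1C2 | intermediate
45 | CNP0564661.1 | CC(C)C(=O)C1=C(O)C(C)(C)C(=O)C2=C1O[C@]1(C)CC[C@@H](C(C)(C)O)/C=C\[C@@H](C)CC[C@H]1C2 | target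

Total step count: 32 (26 on the main line, 4 for bromide 38, 1 each for reagents 10 and 27).
Longest linear sequence: 26 steps from 1 (steps 1–4, 6–17, 19–23, 28–32).

Steps most likely to fail

Step 15. The resident C1 centre and the ligand may act against each other, so that facial selection at C10 is poor and the cis C9/C2 diastereomer forms, or ionisation is slow and the carbonate is lost to hydrolysis. The fallback replaces catalyst control by reagent-controlled epoxidation and a stereospecific ring opening; it sets out from 19 and comes back at 22. Sharpless asymmetric epoxidation of 19 (Ti(OiPr)4, D-(−)-diethyl tartrate, t-BuOOH, 4 Å sieves, CH2Cl2, −20 °C) should give the (2R,3R)-epoxy alcohol F1. Bu4NF/AcOH then frees the epoxy phenol F2. Catalytic camphorsulfonic acid in CH2Cl2 closes ring B by 6-exo attack of Cf–OH at C10 with inversion and gives the chroman diol F3. NaIO4 cleaves the diol to the chroman-2-carbaldehyde F4, and Wittig methylenation (Ph3PCH3Br, KOtBu) restores the vinyl group of 22.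

Step 29. Intermolecular metathesis (oligomerisation) may outrun closure of the strained ten-membered ring, the catalyst may stall at the hindered C7 vinyl group, or the E alkene may form. The fallback closes the ring by carbonyl coupling instead; it sets out from 40 and comes back at 41. The tertiary alcohol of 40 is silylated (Et3SiCl, imidazole, DMAP, DMF) to the triethylsilyl ether F5. Lemieux–Johnson cleavage of both vinyl groups (OsO4 cat., NaIO4, 2,6-lutidine, dioxane/H2O) gives the dialdehyde F6. McMurry coupling under high dilution (TiCl3(DME)1.5, Zn–Cu couple, DME, reflux, slow addition) should give the silylated (5Z)-tricycle F7, the cis alkene again being the less strained one, and Bu4NF returns 41.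

Step 28. Substitution at the β-branched C2 tosylate next to the quaternary C10 may be so slow that reduction, elimination or homocoupling of the Grignard reagent take over, and slow homoallyl–cyclopropylcarbinyl interconversion of 39 could erode the C4 configuration. The fallback uses a sulfone-stabilised carbanion instead of the Grignard reagent; it sets out from 33 and 38 and comes back at 40. Finkelstein exchange of 33 (NaI, acetone, reflux) gives the iodide F8. Bromide 38 and PhSO2Na in DMF give the sulfone F9. Lithiated F9 (n-BuLi, THF/DMPU, −78 °C, 2.2 equiv) is alkylated by F8 to the sulfone F10 (both C3 epimers). Reductive desulfonylation (Na(Hg), Na2HPO4, MeOH, −20 °C) then gives 40.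

Further compounds

F1 | step 15 | {(2R,3R)-3-[(2R)-1-(benzyloxy)-3-{2,4-bis(methoxymethoxy)-3-methyl-6-[(triisopropylsilyl)oxy]phenyl}propan-2-yl]-3-methyloxiran-2-yl}methanol | OC[C@H]1O[C@]1(C)[C@@H](COCc2ccccc2)Cc2c(O[Si](C(C)C)(C(C)C)C(C)C)cc(OCOC)c(C)c2OCOC
F2 | step 15 | {(2R,3R)-3-[(2R)-1-(benzyloxy)-3-[6-hydroxy-2,4-bis(methoxymethoxy)-3-methylphenyl]propan-2-yl]-3-methyloxiran-2-yl}methanol | OC[C@H]1O[C@]1(C)[C@@H](COCc2ccccc2)Cc2c(O)cc(OCOC)c(C)c2OCOC
F3 | step 15 | (1R)-1-[(2S,3R)-3-[(benzyloxy)methyl]-5,7-bis(methoxymethoxy)-2,6-dimethylchroman-2-yl]ethane-1,2-diol | COCOc1c(C)c(OCOC)c2c(c1)O[C@](C)([C@H](O)CO)[C@@H](COCc1ccccc1)C2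
F4 | step 15 | (2S,3R)-3-[(benzyloxy)methyl]-5,7-bis(methoxymethoxy)-2,6-dimethylchromane-2-carbaldehyde | COCOc1c(C)c(OCOC)c2c(c1)O[C@](C)(C=O)[C@@H](COCc1ccccc1)C2
F5 | step 29 | triethylsilyl ether of 40 at the C11 hydroxyl | COCOc1c(C)c(OCOC)c2c(c1)O[C@](C)(CC[C@@H](C(C)(C)O[Si](CC)(CC)CC)C=C)[C@@H](CC[C@H](C)C=C)C2
F6 | step 29 | C5,C6-dialdehyde from cleavage of both vinyl groups of F5 | COCOc1c(C)c(OCOC)c2c(c1)O[C@](C)(CC[C@@H](C(C)(C)O[Si](CC)(CC)CC)C=O)[C@@H](CC[C@H](C)C=O)C2
F7 | step 29 | triethylsilyl ether of 41 at the C11 hydroxyl | COCOc1c(C)c(OCOC)c2c(c1)O[C@]1(C)CC[C@@H](C(C)(C)O[Si](CC)(CC)CC)/C=C\[C@@H](C)CC[C@H]1C2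
F8 | step 28 | (3R)-3-{2-[(2R,3S)-3-(iodomethyl)-5,7-bis(methoxymethoxy)-2,6-dimethylchroman-2-yl]ethyl}-2-methylpent-4-en-2-ol | COCOc1c(C)c(OCOC)c2c(c1)O[C@](C)(CC[C@@H](C(C)(C)O)C=C)[C@@H](CI)C2
F9 | step 28 | (R)-[(2-methylbut-3-en-1-yl)sulfonyl]benzene | C=C[C@@H](C)CS(=O)(=O)c1ccccc1
F10 | step 28 | C3-phenylsulfonyl derivative of 40 (both C3 epimers) | COCOc1c(C)c(OCOC)c2c(c1)O[C@](C)(CC[C@@H](C(C)(C)O)C=C)[C@@H](CC([C@H](C)C=C)S(=O)(=O)c1ccccc1)C2
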